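Each quinone ring (C1 carbonyl between C2–OH and C6–Me, C3 tether, C4 carbonyl, C5–OMe) is disconnected at C1–C2, and the twofold symmetry about the central CH2 of the C13 tether lets both rings be made at once. The precursor is a tethered bis(4-alkenyl-4-hydroxycyclobutenone): C4–C5(OMe)–C6(Me)–C1 derive from a squarate-based cyclobutenone, C3–C2 from a 2-lithioalk-1-ene. On heating, each four-membered ring opens to a dienylketene whose ketene carbon C1 bonds to the alkene terminus C2 in a 6π electrocyclization; oxidation then gives both quinone rings in one operation. The C2 hydroxyl is added afterwards by epoxidation and isomerization.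

Key step: step 4

Remark: the target is 3,3'-(tridecane-1,13-diyl)bis(2-hydroxy-5-methoxy-6-methyl-1,4-benzoquinone), achiral, C29H40O8; the ring numbering used in the overview is kept in all explanations. Steps 2 to 6 are two-directional, so each acts once at either end of the tether: two molecules of 6 are built into 8 in step 2 (C11 + 2 × C3 = C17) and two molecules of 4 into 11 in step 3 (C17 + 2 × C6 = C29). Compounds 2, 3, 10, 11 and 16 carry stereocentres that form without control (racemic or diastereomeric mixtures); all are destroyed on the way to the achiral target, so their SMILES are written without configuration.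

Step 1
Reactants: 1 dimethyl squarate (3,4-dimethoxycyclobut-3-ene-1,2-dione)
Product: 4 3-methoxy-4-methylcyclobut-3-ene-1,2-dione, via lithium alkoxide adduct 2 (not isolated), via tertiary trifluoroacetate 3 (not isolated)
Conditions: MeLi (1.05 equiv), THF, −78 °C; then (CF3CO)2O, −78 °C to 0 °C; H2O work-up
Reagents that add atoms: methyllithium, C[Li]; water, O
Why: 1,2-addition of MeLi to one of the equivalent squarate carbonyls gives alkoxide 2, whose trifluoroacetate 3 ionizes to a methoxy-stabilized cyclobutenyl cation that takes up water at the methoxy-bearing terminus and loses methanol, the standard squarate-to-3-alkoxy-4-alkylcyclobutenedione transposition.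

Step 2
Reactants: 5 1,11-dibromoundecane; 6 2,3-dibromopropene (2.5 equiv)
Product: 8 2,16-dibromoheptadeca-1,16-diene, via undecane-1,11-diylbis(magnesium bromide) 7 (not isolated)
Conditions: Mg (2.4 equiv), THF, reflux; then 6 (2.5 equiv), CuI (5 mol %), THF, −20 °C to rt
Reagents that add atoms: 2,3-dibromopropene (second molecule of 6), C=C(Br)CBr
Why: twofold Grignard formation followed by copper-catalysed allylic substitution at the CH2Br group of 6 (direct and transposed attack give the same 2-bromoallyl product, and the vinylic bromide is inert) joins one molecule of 6 to each end of the C11 chain, the classical route to 2-bromoalk-1-enes, so that the C11 chain and two C3 units give the C17 dibromodiene.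

Step 3
Reactants: 8 2,16-dibromoheptadeca-1,16-diene; 4 3-methoxy-4-methylcyclobut-3-ene-1,2-dione (2.2 equiv)
Product: 11 4,4'-(heptadeca-1,16-diene-2,16-diyl)bis(4-hydroxy-3-methoxy-2-methylcyclobut-2-en-1-one), via 2,16-dilithioheptadeca-1,16-diene 9 (not isolated), via dilithium dialkoxide 10 (not isolated)
Conditions: t-BuLi (4.2 equiv), Et2O/THF, −78 °C; cannulate into 4 (2.2 equiv), THF, −78 °C; aq. NH4Cl
Reagents that add atoms: 3-methoxy-4-methylcyclobut-3-ene-1,2-dione (second molecule of 4), COC1=C(C)C(=O)C1=O
Why: bromine–lithium exchange gives bis(vinyllithium) 9, each end of which undergoes 1,2-addition to the more electrophilic carbonyl of one molecule of 4 (the one attached to the methoxy-bearing carbon, the other being a deactivated vinylogous ester), as is usual for 3-alkoxy-4-alkylcyclobutenediones; the two carbinol stereocentres form without control and are erased in step 4.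

Step 4
Reactants: 11 4,4'-(heptadeca-1,16-diene-2,16-diyl)bis(4-hydroxy-3-methoxy-2-methylcyclobut-2-en-1-one)
Product: 15 5,5'-(tridecane-1,13-diyl)bis(3-methoxy-2-methylcyclohexa-2,5-diene-1,4-dione), via bis(dienylketene) 12 (not isolated), via bis(cyclohexa-2,4-dienone) 13 (not isolated), via bis(hydroquinone) 14 (not isolated)
Conditions: p-xylene (degassed), reflux; then Ag2O, rt
Reagents that add atoms: none
Why: Each 4-hydroxycyclobutenone of 11 undergoes thermal conrotatory 4π opening of the bond between its carbonyl and carbinol carbons (hydroxyl rotating outward) to dienylketene 12, and the ketene carbon (target C1) then bonds to the terminal CH2 of the 1,1-disubstituted alkene (target C2) in a disrotatory 6π electrocyclization that closes each six-membered carbocycle as dienone 13; enolization gives hydroquinone 14, which Ag2O oxidizes in the same flask to quinone 15. The closest known reaction type is the Liebeskind–Moore ring expansion of 4-alkenyl-4-hydroxycyclobutenones to hydroquinones, here run at both ends of the tether at once. Both rings close by the same all-carbon 6π electrocyclic mode, and no stereocentre is created, while the carbinol stereocentres of 11 are erased. The step needs the correct substituent pattern, which is already fixed by the site of addition in step 3 (methyl ends next to C1, methoxy next to C4), and it needs the alkenyl group cis to the ketene, which the outward rotation of the hydroxyl donor secures. Addition of the hydroxyl to the ketene (5H-furanone formation) is disfavoured for the same torquoselective reason.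

Step 5
Reactants: 15 5,5'-(tridecane-1,13-diyl)bis(3-methoxy-2-methylcyclohexa-2,5-diene-1,4-dione)
Product: 16 1,1'-(tridecane-1,13-diyl)bis(3-methoxy-4-methyl-7-oxabicyclo[4.1.0]hept-3-ene-2,5-dione) (bis-epoxide, each epoxide cis-fused)
Conditions: t-BuOOH (decane solution, 2.5 equiv), DBU (20 mol %), CH2Cl2, 0 °C
Reagents that add atoms: tert-butyl hydroperoxide, CC(C)(C)OO
Why: Weitz–Scheffer nucleophilic epoxidation, in which the tert-butylperoxy anion adds to the unsubstituted carbon C2 of the trisubstituted C2=C3 bond while the tetrasubstituted C5=C6 bond is deactivated by its methoxy donor; each epoxide is necessarily cis-fused and the stereoisomer mixture converges in step 6.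

Step 6
Reactants: 16 bis-epoxide
Product: 17 3,3'-(tridecane-1,13-diyl)bis(2-hydroxy-5-methoxy-6-methylcyclohexa-2,5-diene-1,4-dione) (target)
Conditions: H2SO4 on SiO2, CH2Cl2, rt
Reagents that add atoms: none
Why: acid-promoted isomerization of a 2-alkylquinone epoxide to the 2-hydroxyquinone (phthiocol-type rearrangement), in which enolization at the epoxide C2–H opens the C3–O bond and restores the C2=C3 double bond with oxygen left on C2, without change of oxidation level.

Compound list
1 | dimethyl squarate (3,4-dimethoxycyclobut-3-ene-1,2-dione) | COC1=C(OC)C(=O)C1=O | starting material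
2 | lithium 2,3-dimethoxy-1-methyl-4-oxocyclobut-2-en-1-olate (racemic, formed in the flask) | COC1=C(OC)C(C)([O-])C1=O.[Li+] | intermediate
3 | 2,3-dimethoxy-1-methyl-4-oxocyclobut-2-en-1-yl trifluoroacetate (racemic, formed in the flask) | COC1=C(OC)C(C)(OC(=O)C(F)(F)F)C1=O | intermediate
4 | 3-methoxy-4-methylcyclobut-3-ene-1,2-dione | COC1=C(C)C(=O)C1=O | intermediate
5 | 1,11-dibromoundecane | BrCCCCCCCCCCCBr | starting material
6 | 2,3-dibromopropene | C=C(Br)CBr | starting material
7 | undecane-1,11-diylbis(magnesium bromide) (formed in the flask) | Br[Mg]CCCCCCCCCCC[Mg]Br | intermediate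
8 | 2,16-dibromoheptadeca-1,16-diene | C=C(Br)CCCCCCCCCCCCCC(Br)=C | intermediate
9 | 2,16-dilithioheptadeca-1,16-diene (formed in the flask) | [Li]C(=C)CCCCCCCCCCCCCC(=C)[Li] | intermediate
10 | dilithium dialkoxide of 11 (stereoisomer mixture, formed in the flask) | COC1=C(C)C(=O)C1([O-])C(=C)CCCCCCCCCCCCCC(=C)C1([O-])C(OC)=C(C)C1=O.[Li+].[Li+] | intermediate
11 | 4,4'-(heptadeca-1,16-diene-2,16-diyl)bis(4-hydroxy-3-methoxy-2-methylcyclobut-2-en-1-one) (racemic plus meso mixture) | COC1=C(C)C(=O)C1(O)C(=C)CCCCCCCCCCCCCC(=C)C1(O)C(OC)=C(C)C1=O | intermediate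
12 | (3Z,20Z)-4,20-dihydroxy-3,21-dimethoxy-2,22-dimethyl-5,19-dimethylidenetricosa-1,3,20,22-tetraene-1,23-dione, the bis(dienylketene) (formed in the flask) | O=C=C(C)/C(OC)=C(/O)C(=C)CCCCCCCCCCCCCC(=C)/C(O)=C(OC)\C(C)=C=O | intermediate
13 | 5,5'-(tridecane-1,13-diyl)bis(4-hydroxy-3-methoxy-2-methylcyclohexa-2,4-dien-1-one) (formed in the flask) | COC1=C(C)C(=O)CC(CCCCCCCCCCCCCC2=C(O)C(OC)=C(C)C(=O)C2)=C1O | intermediate
14 | 5,5'-(tridecane-1,13-diyl)bis(3-methoxy-2-methylbenzene-1,4-diol) (formed in the flask) | COc1c(C)c(O)cc(CCCCCCCCCCCCCc2cc(O)c(C)c(OC)c2O)c1O | intermediate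
15 | 5,5'-(tridecane-1,13-diyl)bis(3-methoxy-2-methylcyclohexa-2,5-diene-1,4-dione) | COC1=C(C)C(=O)C=C(CCCCCCCCCCCCCC2=CC(=O)C(C)=C(OC)C2=O)C1=O | intermediate
16 | 1,1'-(tridecane-1,13-diyl)bis(3-methoxy-4-methyl-7-oxabicyclo[4.1.0]hept-3-ene-2,5-dione) (cis-fused epoxides, stereoisomer mixture) | COC1=C(C)C(=O)C2OC2(CCCCCCCCCCCCCC34OC3C(=O)C(C)=C(OC)C4=O)C1=O | intermediate
17 | 3,3'-(tridecane-1,13-diyl)bis(2-hydroxy-5-methoxy-6-methylcyclohexa-2,5-diene-1,4-dione) | COC1=C(C)C(=O)C(O)=C(CCCCCCCCCCCCCC2=C(O)C(=O)C(C)=C(OC)C2=O)C1=O | target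

Total step count: 6
Longest linear sequence: 5 steps (steps 2 to 6: 5 → 8 → 11 → 15 → 16 → 17); step 1 supplies the second fragment.

Steps most likely to fail

Step 4 (key step). The ketene may be captured by the free tertiary hydroxyl, the two ends may convert unevenly, or the free hydroquinone may degrade at reflux. The fallback sets out from 11 and masks the carbinol oxygen before the ring expansion. Silylation with Et3SiOTf and 2,6-lutidine in CH2Cl2 should give 4,4'-(heptadeca-1,16-diene-2,16-diyl)bis[3-methoxy-2-methyl-4-(triethylsilyloxy)cyclobut-2-en-1-one] F1. Thermolysis in p-xylene would run the same 4π/6π sequence, now without an OH that can add to the ketene, and should give 5,5'-(tridecane-1,13-diyl)bis[3-methoxy-2-methyl-4-(triethylsilyloxy)phenol] F2. Oxidative desilylation with (NH4)2Ce(NO3)6 in MeCN/H2O returns to the route at 15.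

Step 5. The peroxide anion may attack the methoxy-bearing carbon by addition–elimination, or the base may degrade the quinone, instead of epoxidizing C2=C3. The fallback sets out from 15 and replaces epoxidation by Thiele–Winter acetoxylation. Ac2O with BF3·OEt2 should add acetate at the only free ring position (C2) and give 3,3'-(tridecane-1,13-diyl)bis(5-methoxy-6-methylbenzene-1,2,4-triyl) hexaacetate F3. Methanolysis with K2CO3 in MeOH should release 3,3'-(tridecane-1,13-diyl)bis(5-methoxy-6-methylbenzene-1,2,4-triol) F4, which air oxidizes in the same flask. This bypasses 16 and returns to the route at 17.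

Step 2. Wurtz-type coupling during formation of the bis-Grignard reagent, or halogen–magnesium exchange at the vinylic bromide, may erode the twofold allylation. The fallback sets out from 5 and builds the 2-bromoalkene ends from alkynes. Twofold alkylation of 5 with 3-lithio-1-(trimethylsilyl)propyne (from 1-(trimethylsilyl)propyne and n-BuLi, THF, −78 °C to rt) should give 1,17-bis(trimethylsilyl)heptadeca-1,16-diyne F5. K2CO3 in MeOH should remove the silyl groups to give heptadeca-1,16-diyne F6. Bromoboration with B-bromo-9-BBN in CH2Cl2 at 0 °C should give 9,9'-[(1Z,16Z)-2,16-dibromoheptadeca-1,16-diene-1,17-diyl]bis(9-borabicyclo[3.3.1]nonane) F7, and protonolysis with AcOH returns to the route at 8.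

Further compounds
F1 | step 4 | 4,4'-(heptadeca-1,16-diene-2,16-diyl)bis[3-methoxy-2-methyl-4-(triethylsilyloxy)cyclobut-2-en-1-one] | COC1=C(C)C(=O)C1(O[Si](CC)(CC)CC)C(=C)CCCCCCCCCCCCCC(=C)C1(O[Si](CC)(CC)CC)C(OC)=C(C)C1=O
F2 | step 4 | 5,5'-(tridecane-1,13-diyl)bis[3-methoxy-2-methyl-4-(triethylsilyloxy)phenol] | COc1c(C)c(O)cc(CCCCCCCCCCCCCc2cc(O)c(C)c(OC)c2O[Si](CC)(CC)CC)c1O[Si](CC)(CC)CC
F3 | step 5 | 3,3'-(tridecane-1,13-diyl)bis(5-methoxy-6-methylbenzene-1,2,4-triyl) hexaacetate | COc1c(C)c(OC(C)=O)c(OC(C)=O)c(CCCCCCCCCCCCCc2c(OC(C)=O)c(OC(C)=O)c(C)c(OC)c2OC(C)=O)c1OC(C)=O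
F4 | step 5 | 3,3'-(tridecane-1,13-diyl)bis(5-methoxy-6-methylbenzene-1,2,4-triol) | COc1c(C)c(O)c(O)c(CCCCCCCCCCCCCc2c(O)c(O)c(C)c(OC)c2O)c1O
F5 | step 2 | 1,17-bis(trimethylsilyl)heptadeca-1,16-diyne | C[Si](C)(C)C#CCCCCCCCCCCCCCC#C[Si](C)(C)C
F6 | step 2 | heptadeca-1,16-diyne | C#CCCCCCCCCCCCCCC#C
F7 | step 2 | 9,9'-[(1Z,16Z)-2,16-dibromoheptadeca-1,16-diene-1,17-diyl]bis(9-borabicyclo[3.3.1]nonane) | Br/C(CCCCCCCCCCCCC/C(Br)=C/B1C2CCCC1CCC2)=C\B1C2CCCC1CCC2
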